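**Plan**
- Retrosynthesis: the four benzyl ethers come off last (hydrogenolysis). Before that, the two aryl ester C(=O)–O bonds at O1 (acetoxybutanoate) and O4 (phenylpropanoate) are cut, then the C4–C5 bond of the central ring. This leads to a 4-alkenyl-4-(methoxymethoxy)cyclobutenone, which is cut at its C4–alkenyl bond into an aryl(benzyloxy)cyclobutenedione and an α-aryl-β-benzyloxyvinyllithium.
- Enabling feature: the central benzene ring (C1–C6) is a hydroquinone with oxygens at C1 and C4, OH at C2/C5 and aryl groups at C3/C6. A ketene carbon delivers C4–OH as the only free phenol, para to C1–O, which arrives capped as an acetal, so the two ester oxygens are distinguished.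
- Forward order: squaric acid → dibenzyl squarate → aryl(benzyloxy)cyclobutenedione; alkenyllithium addition with MOM capture; thermal ring expansion builds the central ring (the only ring made, all other rings are bought); phenylpropanoylation, MOM removal, acetoxybutanoylation, hydrogenolysis.
- Stereochemistry: the single (S) centre comes from (S)-3-hydroxybutanoic acid and is never made reactive. The quaternary centre of the cyclobutenone is racemic and vanishes on aromatisation.

Key step: step 7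

Assumption: enol ether 14 and bromide 16 are carried as E/Z mixtures (geometry not drawn), because that carbon ends as an aromatic ring atom; compounds 6, 7, 15, 18, 19 and 21 are racemic.

**Step 1**
Reactants: 1 squaric acid
Product: 3 3,4-bis(benzyloxy)cyclobut-3-ene-1,2-dione (dibenzyl squarate), via monobenzyl squarate 2 (not isolated)
Conditions: BnOH (excess), toluene, reflux, Dean–Stark
Reagents that add atoms: benzyl alcohol, OCc1ccccc1
Why: Azeotropic esterification of the strongly acidic vinylogous diacid, the standard entry to dialkyl squarates, is driven to the diester by removal of water.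

**Step 2**
Reactants: 4 1-(benzyloxy)-4-bromobenzene; 3 dibenzyl squarate
Product: 8 3-(benzyloxy)-4-[4-(benzyloxy)phenyl]cyclobut-3-ene-1,2-dione, via aryllithium 5 (not isolated), via lithium alkoxide 6 (not isolated), via hydroxycyclobutenone 7 (not isolated)
Conditions: n-BuLi, THF, −78 °C; then 3 (inverse addition), −78 °C; then 12 M HCl, CH2Cl2, −78 °C → rt
Reagents that add atoms: none
Why: Bromine–lithium exchange gives the aryllithium, which adds once (1,2-addition) to a squarate carbonyl at −78 °C, and acid then ionises the tertiary benzylic alcohol with allylic transposition and loss of benzyl alcohol from the resulting hemiketal, the usual squarate route to 3-aryl-4-alkoxycyclobutenediones.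

**Step 3**
Reactants: 9 benzyl chloromethyl ether; 10 triphenylphosphine
Product: 11 (benzyloxymethyl)triphenylphosphonium chloride
Conditions: toluene, 80 °C
Reagents that add atoms: none
Why: SN2 quaternisation of triphenylphosphine by the highly reactive α-chloro ether gives the phosphonium salt.

**Step 4**
Reactants: 11 (benzyloxymethyl)triphenylphosphonium chloride; 12 4-(benzyloxy)benzaldehyde
Product: 14 1-(benzyloxy)-4-[2-(benzyloxy)ethenyl]benzene (E/Z mixture), via phosphonium ylide 13 (not isolated)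
Conditions: KOtBu, THF, 0 °C; then 12, 0 °C → rt
Reagents that add atoms: none
Why: Wittig alkoxymethylenation of an aromatic aldehyde with the non-stabilised alkoxymethylide is routine, and the E/Z mixture is acceptable because the geometry is erased later.

**Step 5**
Reactants: 14 1-(benzyloxy)-4-[2-(benzyloxy)ethenyl]benzene
Product: 16 1-(benzyloxy)-4-[2-(benzyloxy)-1-bromoethenyl]benzene, via vicinal dibromide 15 (not isolated)
Conditions: Br2, CH2Cl2, −78 °C; then DBU, −78 °C → rt
Reagents that add atoms: bromine, BrBr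
Why: Bromine adds across the electron-rich enol ether in the cold and the α-bromo ether then ionises to an oxocarbenium ion that loses the acidic benzylic proton, the classical bromination–dehydrobromination route to β-bromo enol ethers.

**Step 6**
Reactants: 16 1-(benzyloxy)-4-[2-(benzyloxy)-1-bromoethenyl]benzene; 8 3-(benzyloxy)-4-[4-(benzyloxy)phenyl]cyclobut-3-ene-1,2-dione
Product: 19 rac-3-(benzyloxy)-4-{2-(benzyloxy)-1-[4-(benzyloxy)phenyl]ethenyl}-2-[4-(benzyloxy)phenyl]-4-(methoxymethoxy)cyclobut-2-en-1-one, via alkenyllithium 17 (not isolated), via lithium cyclobutenolate 18 (not isolated)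
Conditions: t-BuLi (2 equiv), THF, −78 °C; then 8, −78 °C; then MOMCl, −78 → 0 °C
Reagents that add atoms: chloromethyl methyl ether (MOMCl), COCCl
Why: Bromine–lithium exchange gives the 2-alkoxyvinyllithium, which adds 1,2 to the ketone-like carbonyl next to the benzyloxy-bearing carbon (the other carbonyl is deactivated as a vinylogous ester), and the lithium alkoxide is O-alkylated by MOMCl (Williamson-type) before warming, the new quaternary centre being formed racemic and erased in step 7.

**Step 7**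
Reactants: 19 rac-3-(benzyloxy)-4-{2-(benzyloxy)-1-[4-(benzyloxy)phenyl]ethenyl}-2-[4-(benzyloxy)phenyl]-4-(methoxymethoxy)cyclobut-2-en-1-one
Product: 22 2,5-bis(benzyloxy)-3,6-bis[4-(benzyloxy)phenyl]-4-(methoxymethoxy)phenol, via dienylketene 20 (not isolated), via cyclohexadienone 21 (not isolated)
Conditions: toluene (degassed), 110 °C, argon
Reagents that add atoms: none
Why: Heating triggers conrotatory 4π opening of the C1–C4 bond of the cyclobutenone, the donor methoxymethoxy group turning outward and the alkenyl group inward, to give the (3Z)-dienylketene 20. Thermal disrotatory 6π electrocyclisation then joins the ketene carbon to the benzyloxy-bearing vinyl carbon, closing the six-membered carbocycle as cyclohexa-2,4-dienone 21, and enolisation gives phenol 22. The closest known reaction type is the Moore rearrangement of squarate-derived 4-alkenyl-4-alkoxycyclobutenones to hydroquinone monoethers. No stereocentre survives: the racemic quaternary carbon becomes sp2 on opening and the transient sp3 carbon of 21 is lost on tautomerisation. The step needs the alkenyl group cis to the ketene, which the outward torquoselectivity of the oxygen substituent secures, while the substitution pattern was fixed by the regioselective addition in step 6; either geometry of the enol ether terminus can close because the ketene carbon is sterically undemanding.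

**Step 8**
Reactants: 22 2,5-bis(benzyloxy)-3,6-bis[4-(benzyloxy)phenyl]-4-(methoxymethoxy)phenol; 23 3-phenylpropanoyl chloride
Product: 24 2,5-bis(benzyloxy)-3,6-bis[4-(benzyloxy)phenyl]-4-(methoxymethoxy)phenyl 3-phenylpropanoate
Conditions: Et3N, DMAP (cat.), CH2Cl2, 0 °C → rt
Reagents that add atoms: none
Why: Nucleophile-catalysed acylation by an acid chloride esterifies the only free hydroxyl, since every other oxygen is an ether or acetal.

**Step 9**
Reactants: 24 2,5-bis(benzyloxy)-3,6-bis[4-(benzyloxy)phenyl]-4-(methoxymethoxy)phenyl 3-phenylpropanoate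
Product: 25 2,5-bis(benzyloxy)-3,6-bis[4-(benzyloxy)phenyl]-4-hydroxyphenyl 3-phenylpropanoate
Conditions: CF3CO2H, CH2Cl2, 0 °C; then H2O
Reagents that add atoms: none
Why: Acid-catalysed cleavage of the aryl methoxymethyl acetal through its oxocarbenium ion proceeds under mild conditions that leave the aryl ester and the aryl benzyl ethers intact.

**Step 10**
Reactants: 26 (S)-3-hydroxybutanoic acid
Product: 27 (3S)-3-(acetyloxy)butanoic acid
Conditions: Ac2O, pyridine, 0 °C → rt; then H2O
Reagents that add atoms: acetic anhydride, CC(=O)OC(C)=O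
Why: O-Acetylation of the secondary alcohol does not touch the C–O bond of the stereocentre, and any mixed anhydride is hydrolysed on aqueous work-up.

**Step 11**
Reactants: 25 2,5-bis(benzyloxy)-3,6-bis[4-(benzyloxy)phenyl]-4-hydroxyphenyl 3-phenylpropanoate; 27 (3S)-3-(acetyloxy)butanoic acid
Product: 29 2,5-bis(benzyloxy)-3,6-bis[4-(benzyloxy)phenyl]-4-[(3-phenylpropanoyl)oxy]phenyl (3S)-3-(acetyloxy)butanoate, via O-acylisourea 28 (not isolated)
Conditions: DIC, DMAP (cat.), CH2Cl2, 0 °C → rt
Reagents that add atoms: none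
Why: Steglich esterification acylates the hindered phenol under nearly neutral conditions in the cold, which limits β-elimination of acetate and leaves the (S) centre a spectator.

**Step 12**
Reactants: 29 2,5-bis(benzyloxy)-3,6-bis[4-(benzyloxy)phenyl]-4-[(3-phenylpropanoyl)oxy]phenyl (3S)-3-(acetyloxy)butanoate
Product: 30 2,5-dihydroxy-3,6-bis(4-hydroxyphenyl)-4-[(3-phenylpropanoyl)oxy]phenyl (3S)-3-(acetyloxy)butanoate (CNP0332078.1)
Conditions: H2 (1 atm), Pd/C, EtOAc, rt
Reagents that add atoms: none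
Why: Catalytic hydrogenolysis cleaves the four aryl benzyl ethers in neutral ethyl acetate without touching the aryl esters, the acetate or the stereocentre, and the absence of base avoids acyl migration to the freed neighbouring hydroxyls.

**Compound list**
1 | squaric acid (3,4-dihydroxycyclobut-3-ene-1,2-dione) | O=C1C(=O)C(O)=C1O | starting material
2 | 3-(benzyloxy)-4-hydroxycyclobut-3-ene-1,2-dione (monobenzyl squarate) | O=C1C(=O)C(OCc2ccccc2)=C1O | intermediate
3 | 3,4-bis(benzyloxy)cyclobut-3-ene-1,2-dione (dibenzyl squarate) | O=C1C(=O)C(OCc2ccccc2)=C1OCc1ccccc1 | intermediate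
4 | 1-(benzyloxy)-4-bromobenzene | Brc1ccc(OCc2ccccc2)cc1 | starting material
5 | [4-(benzyloxy)phenyl]lithium | [Li]c1ccc(OCc2ccccc2)cc1 | intermediate
6 | lithium 2,3-bis(benzyloxy)-1-[4-(benzyloxy)phenyl]-4-oxocyclobut-2-en-1-olate (racemic) | [Li]OC1(c2ccc(OCc3ccccc3)cc2)C(=O)C(OCc2ccccc2)=C1OCc1ccccc1 | intermediate
7 | rac-2,3-bis(benzyloxy)-4-[4-(benzyloxy)phenyl]-4-hydroxycyclobut-2-en-1-one | OC1(c2ccc(OCc3ccccc3)cc2)C(=O)C(OCc2ccccc2)=C1OCc1ccccc1 | intermediate
8 | 3-(benzyloxy)-4-[4-(benzyloxy)phenyl]cyclobut-3-ene-1,2-dione | O=C1C(=O)C(c2ccc(OCc3ccccc3)cc2)=C1OCc1ccccc1 | intermediate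
9 | benzyl chloromethyl ether | ClCOCc1ccccc1 | starting material
10 | triphenylphosphine | c1ccc(cc1)P(c1ccccc1)c1ccccc1 | starting material
11 | (benzyloxymethyl)triphenylphosphonium chloride | [Cl-].c1ccc(cc1)COC[P+](c1ccccc1)(c1ccccc1)c1ccccc1 | intermediate
12 | 4-(benzyloxy)benzaldehyde | O=Cc1ccc(OCc2ccccc2)cc1 | starting material
13 | (benzyloxymethylidene)triphenylphosphorane | C(OCc1ccccc1)=P(c1ccccc1)(c1ccccc1)c1ccccc1 | intermediate
14 | 1-(benzyloxy)-4-[2-(benzyloxy)ethenyl]benzene (E/Z mixture) | C(=COCc1ccccc1)c1ccc(OCc2ccccc2)cc1 | intermediate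
15 | 1-(benzyloxy)-4-[2-(benzyloxy)-1,2-dibromoethyl]benzene (diastereomer mixture, racemic) | BrC(OCc1ccccc1)C(Br)c1ccc(OCc2ccccc2)cc1 | intermediate
16 | 1-(benzyloxy)-4-[2-(benzyloxy)-1-bromoethenyl]benzene (geometry not defined) | BrC(=COCc1ccccc1)c1ccc(OCc2ccccc2)cc1 | intermediate
17 | {2-(benzyloxy)-1-[4-(benzyloxy)phenyl]ethenyl}lithium | [Li]C(=COCc1ccccc1)c1ccc(OCc2ccccc2)cc1 | intermediate
18 | lithium 2-(benzyloxy)-1-{2-(benzyloxy)-1-[4-(benzyloxy)phenyl]ethenyl}-3-[4-(benzyloxy)phenyl]-4-oxocyclobut-2-en-1-olate (racemic) | [Li]OC1(C(=COCc2ccccc2)c2ccc(OCc3ccccc3)cc2)C(=O)C(c2ccc(OCc3ccccc3)cc2)=C1OCc1ccccc1 | intermediate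
19 | rac-3-(benzyloxy)-4-{2-(benzyloxy)-1-[4-(benzyloxy)phenyl]ethenyl}-2-[4-(benzyloxy)phenyl]-4-(methoxymethoxy)cyclobut-2-en-1-one | O=C1C(c2ccc(OCc3ccccc3)cc2)=C(OCc2ccccc2)C1(OCOC)C(=COCc1ccccc1)c1ccc(OCc2ccccc2)cc1 | intermediate
20 | (3Z)-3,6-bis(benzyloxy)-2,5-bis[4-(benzyloxy)phenyl]-4-(methoxymethoxy)hexa-1,3,5-trien-1-one | O=C=C(c1ccc(OCc2ccccc2)cc1)/C(OCc1ccccc1)=C(/OCOC)C(=COCc1ccccc1)c1ccc(OCc2ccccc2)cc1 | intermediate
21 | rac-3,6-bis(benzyloxy)-2,5-bis[4-(benzyloxy)phenyl]-4-(methoxymethoxy)cyclohexa-2,4-dien-1-one | O=C1C(c2ccc(OCc3ccccc3)cc2)=C(OCc2ccccc2)C(OCOC)=C(c2ccc(OCc3ccccc3)cc2)C1OCc1ccccc1 | intermediate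
22 | 2,5-bis(benzyloxy)-3,6-bis[4-(benzyloxy)phenyl]-4-(methoxymethoxy)phenol | Oc1c(OCc2ccccc2)c(-c2ccc(OCc3ccccc3)cc2)c(OCOC)c(OCc2ccccc2)c1-c1ccc(OCc2ccccc2)cc1 | intermediate
23 | 3-phenylpropanoyl chloride | O=C(Cl)CCc1ccccc1 | starting material
24 | 2,5-bis(benzyloxy)-3,6-bis[4-(benzyloxy)phenyl]-4-(methoxymethoxy)phenyl 3-phenylpropanoate | O=C(CCc1ccccc1)Oc1c(OCc2ccccc2)c(-c2ccc(OCc3ccccc3)cc2)c(OCOC)c(OCc2ccccc2)c1-c1ccc(OCc2ccccc2)cc1 | intermediate
25 | 2,5-bis(benzyloxy)-3,6-bis[4-(benzyloxy)phenyl]-4-hydroxyphenyl 3-phenylpropanoate | O=C(CCc1ccccc1)Oc1c(OCc2ccccc2)c(-c2ccc(OCc3ccccc3)cc2)c(O)c(OCc2ccccc2)c1-c1ccc(OCc2ccccc2)cc1 | intermediate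
26 | (S)-3-hydroxybutanoic acid | C[C@H](O)CC(=O)O | starting material
27 | (3S)-3-(acetyloxy)butanoic acid | CC(=O)O[C@@H](C)CC(=O)O | intermediate
28 | O-[(3S)-3-(acetyloxy)butanoyl]-N,N'-diisopropylisourea | CC(=O)O[C@@H](C)CC(=O)OC(=NC(C)C)NC(C)C | intermediate
29 | 2,5-bis(benzyloxy)-3,6-bis[4-(benzyloxy)phenyl]-4-[(3-phenylpropanoyl)oxy]phenyl (3S)-3-(acetyloxy)butanoate | CC(=O)O[C@@H](C)CC(=O)Oc1c(OCc2ccccc2)c(-c2ccc(OCc3ccccc3)cc2)c(OC(=O)CCc2ccccc2)c(OCc2ccccc2)c1-c1ccc(OCc2ccccc2)cc1 | intermediate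
30 | 2,5-dihydroxy-3,6-bis(4-hydroxyphenyl)-4-[(3-phenylpropanoyl)oxy]phenyl (3S)-3-(acetyloxy)butanoate | CC(=O)O[C@@H](C)CC(=O)Oc1c(O)c(-c2ccc(O)cc2)c(OC(=O)CCc2ccccc2)c(O)c1-c1ccc(O)cc1 | target

**Step count and risks**
Total: 12 steps. Longest linear sequence: 9 steps (steps 3, 4, 5, 6, 7, 8, 9, 11 and 12, from benzyl chloromethyl ether 9).

Steps most likely to fail:

1. Step 6. The crowded tertiary lithium alkoxide 18 may be O-alkylated too slowly, so that on warming it fragments or the ring opens before the oxygen is capped. The fallback sets out from 8 and 16 and gives up the acetal altogether. Alkenyllithium 17 is added as before, but the mixture is quenched at −78 °C with aqueous NH4Cl to give the tertiary alcohol rac-3-(benzyloxy)-4-{2-(benzyloxy)-1-[4-(benzyloxy)phenyl]ethenyl}-2-[4-(benzyloxy)phenyl]-4-hydroxycyclobut-2-en-1-one F2. Heating F2 in degassed toluene at 110 °C should run the same ring expansion through the hydroxy dienylketene F3 and the hydroxy cyclohexadienone F4 to the hydroquinone 2,5-bis(benzyloxy)-3,6-bis[4-(benzyloxy)phenyl]benzene-1,4-diol F5, which is worked up under argon with aqueous Na2S2O4 to keep it reduced. The two hydroxyls of F5 are equivalent by symmetry, so one equivalent of 23 with Et3N and DMAP (cat.) in CH2Cl2 at −20 °C gives the monoester statistically; recovered F5 is recycled. The route is rejoined at 25.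

2. Step 5. Hydrogen bromide may be lost toward the oxygen-bearing carbon, or the p-alkoxybenzylic bromide may ionise, eroding the regiochemistry of the vinyl bromide. The fallback sets out from 14. Bromoalkoxylation with NBS and benzyl alcohol in CH2Cl2 at −40 °C gives the bromo acetal 1-(benzyloxy)-4-[2,2-bis(benzyloxy)-1-bromoethyl]benzene F1. TMSOTf and i-Pr2NEt in CH2Cl2 at −20 °C (acetal-to-enol-ether elimination) then ionise the acetal and remove the benzylic proton, the only one available, so the bromine can only end on the aryl-bearing carbon. The route is rejoined at 16.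

3. Step 11. Base-induced β-elimination of acetate from the activated acid (crotonate formation) may compete with the slow acylation of the di-ortho-substituted phenol. The fallback sets out from 26 and introduces the acetyl group last. TBSCl and imidazole in DMF give the bis-silyl compound tert-butyldimethylsilyl (3S)-3-[(tert-butyldimethylsilyl)oxy]butanoate F6. K2CO3 in MeOH/THF/H2O cleaves only the silyl ester to give (3S)-3-[(tert-butyldimethylsilyl)oxy]butanoic acid F7. DIC/DMAP coupling with 25 gives 2,5-bis(benzyloxy)-3,6-bis[4-(benzyloxy)phenyl]-4-[(3-phenylpropanoyl)oxy]phenyl (3S)-3-[(tert-butyldimethylsilyl)oxy]butanoate F8; a silyloxy group is a poor leaving group, so elimination is suppressed. HF·pyridine in THF frees the alcohol 2,5-bis(benzyloxy)-3,6-bis[4-(benzyloxy)phenyl]-4-[(3-phenylpropanoyl)oxy]phenyl (3S)-3-hydroxybutanoate F9. Ac2O in pyridine at 0 °C acetylates it, and the route is rejoined at 29.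

**Further compounds**
F1 | step 5 | 1-(benzyloxy)-4-[2,2-bis(benzyloxy)-1-bromoethyl]benzene (racemic) | BrC(c1ccc(OCc2ccccc2)cc1)C(OCc1ccccc1)OCc1ccccc1
F2 | step 6 | rac-3-(benzyloxy)-4-{2-(benzyloxy)-1-[4-(benzyloxy)phenyl]ethenyl}-2-[4-(benzyloxy)phenyl]-4-hydroxycyclobut-2-en-1-one | O=C1C(c2ccc(OCc3ccccc3)cc2)=C(OCc2ccccc2)C1(O)C(=COCc1ccccc1)c1ccc(OCc2ccccc2)cc1
F3 | step 6 | (3Z)-3,6-bis(benzyloxy)-2,5-bis[4-(benzyloxy)phenyl]-4-hydroxyhexa-1,3,5-trien-1-one | O=C=C(c1ccc(OCc2ccccc2)cc1)/C(OCc1ccccc1)=C(/O)C(=COCc1ccccc1)c1ccc(OCc2ccccc2)cc1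
F4 | step 6 | rac-3,6-bis(benzyloxy)-2,5-bis[4-(benzyloxy)phenyl]-4-hydroxycyclohexa-2,4-dien-1-one | O=C1C(c2ccc(OCc3ccccc3)cc2)=C(OCc2ccccc2)C(O)=C(c2ccc(OCc3ccccc3)cc2)C1OCc1ccccc1
F5 | step 6 | 2,5-bis(benzyloxy)-3,6-bis[4-(benzyloxy)phenyl]benzene-1,4-diol | Oc1c(OCc2ccccc2)c(-c2ccc(OCc3ccccc3)cc2)c(O)c(OCc2ccccc2)c1-c1ccc(OCc2ccccc2)cc1
F6 | step 11 | tert-butyldimethylsilyl (3S)-3-[(tert-butyldimethylsilyl)oxy]butanoate | C[C@H](O[Si](C)(C)C(C)(C)C)CC(=O)O[Si](C)(C)C(C)(C)C
F7 | step 11 | (3S)-3-[(tert-butyldimethylsilyl)oxy]butanoic acid | C[C@H](O[Si](C)(C)C(C)(C)C)CC(=O)O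
F8 | step 11 | 2,5-bis(benzyloxy)-3,6-bis[4-(benzyloxy)phenyl]-4-[(3-phenylpropanoyl)oxy]phenyl (3S)-3-[(tert-butyldimethylsilyl)oxy]butanoate | C[C@H](O[Si](C)(C)C(C)(C)C)CC(=O)Oc1c(OCc2ccccc2)c(-c2ccc(OCc3ccccc3)cc2)c(OC(=O)CCc2ccccc2)c(OCc2ccccc2)c1-c1ccc(OCc2ccccc2)cc1
F9 | step 11 | 2,5-bis(benzyloxy)-3,6-bis[4-(benzyloxy)phenyl]-4-[(3-phenylpropanoyl)oxy]phenyl (3S)-3-hydroxybutanoate | C[C@H](O)CC(=O)Oc1c(OCc2ccccc2)c(-c2ccc(OCc3ccccc3)cc2)c(OC(=O)CCc2ccccc2)c(OCc2ccccc2)c1-c1ccc(OCc2ccccc2)cc1
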